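Flavanone numbering (O1, C2, C3, C4, C4a, C5–C8, C8a) is used for the corresponding atoms of every intermediate.

## Structural features

- The target is (2S)-5,7-dihydroxy-6-methoxy-8-prenylflavanone: a chroman-4-one (ring C: O1, C2, C3, C4, C4a, C8a) fused through C4a–C8a to benzene ring A, with phenyl ring B on C2.
- C2 is the only stereocenter. It is benzylic and β to the C4 ketone, so deprotonation at C3 opens ring C by retro-oxa-Michael reaction to an achiral chalcone; the configuration is therefore base-labile.
- Ring A is hexasubstituted: acyl carbon at C4a, OH at C5, OMe at C6, OH at C7, prenyl at C8, ether oxygen O1 at C8a. It has no free position and four oxygens in three different states.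
- The real difficulty is regiochemical. The oxygens on C5 and C8a are both ortho to C4a, so in any acylphloroglucinol precursor either one can close ring C. The two outcomes (6-OMe/8-prenyl or 8-OMe/6-prenyl) also interconvert through the chalcone.
- The prenyl alkene is fragile: acid cyclizes it onto the C7 hydroxyl, and it excludes hydrogenolysis, halogenation and strong oxidants late in the route.
- In its triketo tautomer ring A is a cyclohexane-1,3,5-trione with carbonyl carbons C5, C7 and C8a and nucleophilic carbons C4a, C6 and C8. This is the feature the key step exploits: ring A is closed by Claisen condensation (C4a onto C5) on a precursor in which the C8a oxygen is already the ring C ether O1, and C6 and C8 already carry OMe and prenyl.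

## Logic of the disconnections

**12 to 11.** The C4a–C5 bond of ring A is cut (retro-Claisen, after returning ring A to its triketo tautomer). The route in one sentence: ring A is closed last by Claisen cyclization and aromatization of 11, a finished enantiopure ring C that carries C5–C8 as an open α-methoxy β-keto ester chain. The gain is that the hexasubstituted arene, its O1-versus-C5-oxygen assignment, the OMe and the prenyl group all become open-chain features. The demand is that the C8-centred enolate of 11 reacts through C4a with the C5 ester, and that C3 is never deprotonated.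

**11 to 5 and 9.** The C8–C8a bond is cut and the C4 carbonyl is returned to a methyl enol ether, so that C8a becomes a lactone carbonyl already bonded to O1. This splits the molecule into ring C (with C2 set) and the whole C5–C8 chain. The demand is γ-selective acylation of the dianion of 9 at the lactone carbonyl of 5, followed by acid-mediated 1,3-carbonyl transposition. Only O1 can reach C8a in a six-membered ring, so the regiochemistry of ring C is fixed here.

**9 to 6 and 7.** The C6–C7 bond is cut (retro-Claisen). The prenyl group is the native tail of 6 (C8 is its α-carbon) and the methoxy group is native to 7, so ring A is never prenylated or O-methylated selectively. The demand is a clean crossed Claisen acylation of the enolate of 7.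

**5 to 4 to 3 to 1 and 2.** The enol O–CH3 bond, then the lactone O1–C8a bond, then the C4–C4a bond (retro-Claisen) are cut. C2 comes from the bought hydroxy ester 1 with no bond to the stereocenter ever broken. The demand is that none of the three steps enolizes toward C2 with loss of the C2–O bond.

## Other disconnections considered

**Alternative 1:** Cut O1–C2 and then C2–C3, back to 2',4',6'-trihydroxy-3'-methoxy-5'-prenylacetophenone A1 and benzaldehyde.
- Forward: Claisen–Schmidt condensation to chalcone A2, then base- or catalyst-mediated oxa-Michael closure.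
- This is the route most chemists would draw first.
- A2 has two free ortho hydroxyls, so closure gives the target or the 8-methoxy-6-prenyl isomer A3.
- The ring-closing bond forms under the conditions that break it, so neither the regiochemistry nor C2 is under kinetic control.
- A1 itself needs selective O-methylation and C-prenylation of a phloroglucinol with protecting groups.
- The chosen plan fixes O1 before ring A exists and buys C2.

**Alternative 2:** Cut the C2–phenyl bond.
- Forward: enantioselective conjugate addition of phenylboronic acid to the bis-MOM chromone A4, with Pd(OCOCF3)2 (divalent palladium) and a chiral pyridine-oxazoline ligand, to give A5, then deprotection.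
- This would set C2 well on simple chromones.
- It leaves the whole ring A problem in A4, which must be made from an acetophenone like A1 with the same two-oxygen ambiguity.
- A4 is a doubly ortho-substituted, electron-rich and therefore poor acceptor.
- Two acetal groups must finally be removed from an acid-sensitive prenylated flavanone.
- It is longer and solves the easier half of the problem.

**Alternative 3:** Danheiser benzannulation, cutting C4a–C5, C5–C6 and C7–C8.
- Forward: vinylketene A6 (ketene on the C8 carbon of a ring C pyranone) and a siloxyalkyne A7 undergo (2+2) addition, four-electron opening, six-electron closure and tautomerization.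
- The mapping is right for C5–OH, C7–O and C8-prenyl.
- C6–OMe would require an alkyne carrying two different oxygens, which is not a practical reagent.
- With A7 the product is the 6-unsubstituted flavanone A8, and C6 would have to be oxygenated late next to the prenyl alkene and the labile C2.
- The chosen plan keeps the same idea (ring A built onto ring C) but places all six substituents by enolate chemistry.

Key step: step 6

Assumption: 1 and 6 are taken as catalogue compounds; 9, 10 and 11 are carried as mixtures of keto–enol tautomers and of epimers at their enolizable side-chain carbons, all of which converge in step 6.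

## Route

Step 1
Reactants: 1 ethyl (3S)-3-hydroxy-3-phenylpropanoate; 2 tert-butyl acetate
Product: 3 tert-butyl (5S)-5-hydroxy-3-oxo-5-phenylpentanoate
Conditions: LiN(iPr)2 (3.6 equiv), 2 (3.6 equiv), THF, −78 °C; then 1, −78 to −25 °C; aq. NH4Cl
Reagents that add atoms: none
Why: Crossed Claisen condensation; the first equivalent of the lithium enolate of 2 deprotonates the hydroxyl of 1, the second acylates at the ethyl ester and the product is held as its enolate; no bond to the carbinol carbon is touched, so the S configuration should be retained.

Step 2
Reactants: 3 tert-butyl (5S)-5-hydroxy-3-oxo-5-phenylpentanoate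
Product: 4 (6S)-6-phenyloxane-2,4-dione
Conditions: CF3CO2H, CH2Cl2, 0 °C to rt
Reagents that add atoms: none
Why: Acidolysis of the tert-butyl ester and acid-catalysed δ-lactonization to the six-membered β-keto lactone (present mainly as its 4-hydroxy-5,6-dihydropyran-2-one enol); the benzylic C–O bond should not ionize because the cation would sit β to a carbonyl.

Step 3
Reactants: 4 (6S)-6-phenyloxane-2,4-dione
Product: 5 (6S)-4-methoxy-6-phenyl-5,6-dihydro-2H-pyran-2-one
Conditions: Me2SO4 (1.2 equiv), K2CO3, acetone, rt
Reagents that add atoms: dimethyl sulfate, COS(=O)(=O)OC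
Why: O-Methylation of the vinylogous acid; the potassium enolate and a hard methylating agent should favour O- over C-alkylation, giving the vinylogous carbonate in which C4 is masked and C8a is the only carbonyl.

Step 4
Reactants: 6 5-methylhex-4-enoic acid; 7 methyl methoxyacetate
Product: 9 methyl 2-methoxy-7-methyl-3-oxooct-6-enoate, via acyl imidazole 8 (not isolated)
Conditions: 6, CDI (1.1 equiv), THF, rt; added to 7 (2.2 equiv) and LiN(SiMe3)2 (2.2 equiv), THF, −78 °C; aq. NH4Cl
Reagents that add atoms: 1,1'-carbonyldiimidazole, O=C(n1ccnc1)n1ccnc1 (its imidazole is carried only in intermediate 8)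
Why: Crossed Claisen acylation of a preformed α-alkoxy ester enolate by an acyl imidazole; two equivalents of enolate are used because the β-keto ester product quenches one; this joins C6 (with its OMe) to C7 and leaves the prenyl group as the untouched tail of 6.

Step 5
Reactants: 9 methyl 2-methoxy-7-methyl-3-oxooct-6-enoate; 5 (6S)-4-methoxy-6-phenyl-5,6-dihydro-2H-pyran-2-one
Product: 11 methyl 2-methoxy-7-methyl-3-oxo-4-[(2S)-4-oxo-2-phenyl-3,4-dihydro-2H-pyran-6-yl]oct-6-enoate, via open-chain hydroxy enone adduct 10 (not isolated)
Conditions: 9 (2.0 equiv), LiN(iPr)2 (4.1 equiv), THF, −78 to 0 °C; 5 (1.0 equiv), −78 to −20 °C; then 1 M HCl, THF, rt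
Reagents that add atoms: water, O (the C4 carbonyl oxygen of 11 comes from it)
Why: γ-Acylation of a β-keto ester dianion (reaction at C8, the more basic carbon) by the lactone carbonyl gives ring-opened 10, held as its 1,3-diketonate (hence the second equivalent of dianion); acid then re-closes the C2 hydroxyl onto the new C8a ketone and hydrolyses the enol ether (Stork–Danheiser-type 1,3-carbonyl transposition) to the vinylogous ester 11, with C2 untouched and O1 fixed on C8a.

Step 6
Reactants: 11 methyl 2-methoxy-7-methyl-3-oxo-4-[(2S)-4-oxo-2-phenyl-3,4-dihydro-2H-pyran-6-yl]oct-6-enoate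
Product: 12 agrandol, (2S)-5,7-dihydroxy-6-methoxy-8-(3-methylbut-2-en-1-yl)-2-phenyl-2,3-dihydro-4H-chromen-4-one
Conditions: KOt-Bu (1.1 equiv), THF, −20 °C to rt; AcOH
Reagents that add atoms: none
Why: One equivalent of base removes the most acidic proton, C8–H (between the C7 ketone and the vinylogous ester), giving a dienolate delocalized over O7, C8, C8a=C4a and O4 in which C4a is a carbon nucleophile; C4a attacks the C5 ester, methoxide leaves, and the resulting cyclohexenetrione tautomerizes irreversibly to the phenol, consuming the methoxide. The closest known reaction type is the Claisen (phloroglucinol) mode of β-polycarbonyl cyclization, a Dieckmann-type condensation, here with the C8a carbonyl locked as the cyclic enol ether of ring C. Ring A is closed by 6-(enolendo)-exo-trig C-acylation forming C4a–C5; ring C is not touched. No stereocenter is formed; the mixed configurations at C6 and C8 of 11 vanish on aromatization, so all isomers converge. C2 should be retained because C3–H is never removed: the base is consumed by protons about ten pKa units more acidic, and in both the dienolate and the product phenoxide C4 is a vinylogous carboxylate, which deactivates C3–H. The step needs Claisen over aldol and C- over O-acylation: the only other six-membered closure (C6 onto C4) would give a bridged bicyclo[3.3.1] aldolate with a bridgehead C4a=C8a bond that cannot dehydrate and reverts, and O-acylation would need a four- or eight-membered ring. The C6-centred enolate is unproductive but exchanges with the C8 enolate by proton transfer, so the material should funnel through the one irreversible path.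

## Compound list

1 | ethyl (3S)-3-hydroxy-3-phenylpropanoate | CCOC(=O)C[C@H](O)c1ccccc1 | starting material
2 | tert-butyl acetate | CC(=O)OC(C)(C)C | starting material
3 | tert-butyl (5S)-5-hydroxy-3-oxo-5-phenylpentanoate | CC(C)(C)OC(=O)CC(=O)C[C@H](O)c1ccccc1 | intermediate
4 | (6S)-6-phenyloxane-2,4-dione | O=C1CC(=O)C[C@@H](c2ccccc2)O1 | intermediate
5 | (6S)-4-methoxy-6-phenyl-5,6-dihydro-2H-pyran-2-one | O=C1C=C(OC)C[C@@H](c2ccccc2)O1 | intermediate
6 | 5-methylhex-4-enoic acid | CC(C)=CCCC(=O)O | starting material
7 | methyl methoxyacetate | COCC(=O)OC | starting material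
8 | 1-(5-methylhex-4-enoyl)imidazole | CC(C)=CCCC(=O)n1ccnc1 | intermediate
9 | methyl 2-methoxy-7-methyl-3-oxooct-6-enoate | COC(=O)C(OC)C(=O)CCC=C(C)C | intermediate
10 | methyl (6E,9S)-9-hydroxy-2,7-dimethoxy-4-(3-methylbut-2-en-1-yl)-3,5-dioxo-9-phenylnon-6-enoate | COC(=O)C(OC)C(=O)C(CC=C(C)C)C(=O)/C=C(/OC)C[C@H](O)c1ccccc1 | intermediate
11 | methyl 2-methoxy-7-methyl-3-oxo-4-[(2S)-4-oxo-2-phenyl-3,4-dihydro-2H-pyran-6-yl]oct-6-enoate | COC(=O)C(OC)C(=O)C(CC=C(C)C)C1=CC(=O)C[C@@H](c2ccccc2)O1 | intermediate
12 | agrandol, (2S)-5,7-dihydroxy-6-methoxy-8-(3-methylbut-2-en-1-yl)-2-phenyl-2,3-dihydro-4H-chromen-4-one | COc1c(O)c(CC=C(C)C)c2c(c1O)C(=O)C[C@@H](c1ccccc1)O2 | target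

## Step count and least certain steps

Total: 6 steps. Longest linear sequence: 5 steps (steps 1, 2, 3, 5, 6); the second branch is step 4 and joins at step 5.

**Step 6 (key step).**
- Most likely failure: the C-acylation stalls, because the nucleophile is a strongly stabilized, chelated 1,3-dicarbonyl-type enolate and the unproductive C6 enolate competes for the base.
- Forcing it with heat or excess base would invite deprotonation at C3 and retro-oxa-Michael opening of ring C (erosion of configuration at C2), or retro-Claisen cleavage at C7.
- Fallback, from 8 and 5 back to 12, replaces the enolate by a neutral ketene acylation: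
  - 8 is condensed with the lithium enolate of tert-butyl methoxyacetate to give tert-butyl 2-methoxy-7-methyl-3-oxooct-6-enoate F1.
  - The dianion of F1 and 5 give, as in step 5, the open-chain adduct F2 and, after pyridinium tosylate in wet THF, the tert-butyl keto ester pyranone F3.
  - Heating F3 in toluene at 110 °C expels tert-butanol to give the α-methoxy acylketene F4. Its ketene carbon should be attacked by C4a without any base, and tautomerization gives 12.

**Step 5.**
- Most likely failure: proton transfer from the lactone (at C4a or C3) to the strongly basic dianion, with eliminative opening of the lactone, instead of carbonyl addition.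
- Also possible: conjugate addition–elimination at the methoxy-bearing C4, or, in the acid stage, closure of the masked triketone through the C7 enol oxygen to a 4-pyranone.
- Fallback, from 5 and 9 back to 11, uses an acyclic, chelating acyl donor with the hydroxyl masked:
  - 5 is opened with MeNH(OMe)·HCl and i-PrMgCl to (2E,5S)-5-hydroxy-N,3-dimethoxy-N-methyl-5-phenylpent-2-enamide F5.
  - F5 is silylated (TBSCl, imidazole) to its tert-butyldimethylsilyl ether F6.
  - The dianion of 9 adds to F6 to give the silyl-protected open-chain adduct F7.
  - TsOH·H2O in wet THF removes the silyl group, hydrolyses the enol ether and closes ring C to 11.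

**Step 2.**
- Most likely failure: decarboxylation of the transient β-keto acid before lactonization, or acid-promoted dehydration of the benzylic carbinol.
- Fallback, from 1 back to 4, avoids any free β-keto acid:
  - 1 is condensed with excess lithium enolate of methyl acetate to methyl (5S)-5-hydroxy-3-oxo-5-phenylpentanoate F8.
  - F8 lactonizes under base (K2CO3, MeOH, rt; then acidification) by attack of the δ-alkoxide on the methyl ester, giving 4.

**Step 4.**
- Most likely failure: incomplete conversion through proton transfer from product to enolate, self-condensation of the enolate of 7 on warming, or a second acylation.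
- Fallback, from 8 back to 9, is a decarboxylative Claisen condensation:
  - Dimethyl methoxymalonate is half-saponified (KOH, 1 equiv, MeOH) to 2-methoxy-3-methoxy-3-oxopropanoic acid F9.
  - Its magnesium enolate (MgCl2, Et3N, MeCN) is acylated by 8 to the acylated half ester F10.
  - F10 loses carbon dioxide on acidic work-up to give 9.

## Further compounds

F1 | step 6 | tert-butyl 2-methoxy-7-methyl-3-oxooct-6-enoate | CC(C)=CCCC(=O)C(OC)C(=O)OC(C)(C)C
F2 | step 6 | tert-butyl (6E,9S)-9-hydroxy-2,7-dimethoxy-4-(3-methylbut-2-en-1-yl)-3,5-dioxo-9-phenylnon-6-enoate | CC(C)(C)OC(=O)C(OC)C(=O)C(CC=C(C)C)C(=O)/C=C(/OC)C[C@H](O)c1ccccc1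
F3 | step 6 | tert-butyl 2-methoxy-7-methyl-3-oxo-4-[(2S)-4-oxo-2-phenyl-3,4-dihydro-2H-pyran-6-yl]oct-6-enoate | CC(C)(C)OC(=O)C(OC)C(=O)C(CC=C(C)C)C1=CC(=O)C[C@@H](c2ccccc2)O1
F4 | step 6 | 2-methoxy-7-methyl-4-[(2S)-4-oxo-2-phenyl-3,4-dihydro-2H-pyran-6-yl]octa-1,6-diene-1,3-dione | O=C=C(OC)C(=O)C(CC=C(C)C)C1=CC(=O)C[C@@H](c2ccccc2)O1
F5 | step 5 | (2E,5S)-5-hydroxy-N,3-dimethoxy-N-methyl-5-phenylpent-2-enamide | CON(C)C(=O)/C=C(/OC)C[C@H](O)c1ccccc1
F6 | step 5 | (2E,5S)-5-[(tert-butyldimethylsilyl)oxy]-N,3-dimethoxy-N-methyl-5-phenylpent-2-enamide | CON(C)C(=O)/C=C(/OC)C[C@H](O[Si](C)(C)C(C)(C)C)c1ccccc1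
F7 | step 5 | methyl (6E,9S)-9-[(tert-butyldimethylsilyl)oxy]-2,7-dimethoxy-4-(3-methylbut-2-en-1-yl)-3,5-dioxo-9-phenylnon-6-enoate | COC(=O)C(OC)C(=O)C(CC=C(C)C)C(=O)/C=C(/OC)C[C@H](O[Si](C)(C)C(C)(C)C)c1ccccc1
F8 | step 2 | methyl (5S)-5-hydroxy-3-oxo-5-phenylpentanoate | COC(=O)CC(=O)C[C@H](O)c1ccccc1
F9 | step 4 | 2-methoxy-3-methoxy-3-oxopropanoic acid | COC(C(=O)O)C(=O)OC
F10 | step 4 | 2-methoxy-2-(methoxycarbonyl)-7-methyl-3-oxooct-6-enoic acid | COC(=O)C(OC)(C(=O)O)C(=O)CCC=C(C)C
A1 | alternative 1 | 1-[2,4,6-trihydroxy-3-methoxy-5-(3-methylbut-2-en-1-yl)phenyl]ethan-1-one | CC(=O)c1c(O)c(OC)c(O)c(CC=C(C)C)c1O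
A2 | alternative 1 | (2E)-3-phenyl-1-[2,4,6-trihydroxy-3-methoxy-5-(3-methylbut-2-en-1-yl)phenyl]prop-2-en-1-one | O=C(/C=C/c1ccccc1)c1c(O)c(OC)c(O)c(CC=C(C)C)c1O
A3 | alternative 1 | (2S)-5,7-dihydroxy-8-methoxy-6-(3-methylbut-2-en-1-yl)-2-phenyl-2,3-dihydro-4H-chromen-4-one | COc1c(O)c(CC=C(C)C)c(O)c2c1O[C@H](c1ccccc1)CC2=O
A4 | alternative 2 | 6-methoxy-5,7-bis(methoxymethoxy)-8-(3-methylbut-2-en-1-yl)-4H-chromen-4-one | O=c1ccoc2c(CC=C(C)C)c(OCOC)c(OC)c(OCOC)c12
A5 | alternative 2 | (2S)-6-methoxy-5,7-bis(methoxymethoxy)-8-(3-methylbut-2-en-1-yl)-2-phenyl-2,3-dihydro-4H-chromen-4-one | COCOc1c(OC)c(OCOC)c(CC=C(C)C)c2c1C(=O)C[C@@H](c1ccccc1)O2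
A6 | alternative 3 | 5-methyl-2-[(2S)-4-oxo-2-phenyl-3,4-dihydro-2H-pyran-6-yl]hexa-1,4-dien-1-one | O=C=C(CC=C(C)C)C1=CC(=O)C[C@@H](c2ccccc2)O1
A7 | alternative 3 | ethynyloxy[tri(propan-2-yl)]silane | C#CO[Si](C(C)C)(C(C)C)C(C)C
A8 | alternative 3 | (2S)-5-hydroxy-8-(3-methylbut-2-en-1-yl)-2-phenyl-7-{[tri(propan-2-yl)silyl]oxy}-2,3-dihydro-4H-chromen-4-one | CC(C)[Si](Oc1cc(O)c2c(c1CC=C(C)C)O[C@H](c1ccccc1)CC2=O)(C(C)C)C(C)C
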